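The side chain is disconnected at C1′–C2′, between the methylene on C3 of the quinone ring (ring B) and the first olefinic carbon. The (E)-C2′=C3′(CH3) olefin, insulated from ring B by the single C1′ methylene, is the signature of a syn methylmetalation of a terminal alkyne. In one flask, zirconium-catalysed carboalumination of the C38 enyne 18 installs the C3′ methyl and the (E)-alkenyl–aluminium bond, and nickel-catalysed coupling with 2-(chloromethyl)-3-methyl-1,4-naphthoquinone 2 forms C1′–C2′, giving the free quinone directly. The precursor is a methyl-less terminal alkyne carrying the (R) methyl stereocenter (chiral pool) and an all-E hexaprenyl tail assembled from two farnesyl units.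

Key step: step 11

Assumption: side-chain carbons are numbered C1′ (the methylene on ring B) outward, the single stereocenter is C7′ and is (R), and (2E,6E)-farnesyl acetate, (2E,6E)-farnesyl bromide and (S)-3-bromo-2-methylpropan-1-ol are taken as purchasable single isomers.

Step 1
Reactants: 1 2-methylnaphthalene-1,4-dione (menadione)
Product: 2 2-(chloromethyl)-3-methylnaphthalene-1,4-dione
Conditions: HCHO (37% aq.), HCl (g), AcOH, rt
Reagents that add atoms: formaldehyde, C=O; hydrogen chloride, Cl
Why: Blanc-type chloromethylation, in which acid-activated formaldehyde attacks the only unsubstituted quinone carbon (C3) and HCl converts the hydroxymethyl group into the chloride.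

Step 2
Reactants: 3 (S)-3-bromo-2-methylpropan-1-ol; 4 (4-bromobut-1-yn-1-yl)trimethylsilane
Product: 6 (R)-2-methyl-7-(trimethylsilyl)hept-6-yn-1-ol, via homopropargyl Grignard reagent 5 (not isolated)
Conditions: 4, Mg, I2 (cat.), THF, 35 °C (2.3 equiv of 5); then 3, Li2CuCl4 (3 mol%), NMP, THF, −20 °C → rt; aq. NH4Cl
Reagents that add atoms: none
Why: Kochi-type copper-catalysed sp3–sp3 Grignard cross-coupling, in which one equivalent of 5 deprotonates the hydroxyl group and the next displaces the primary bromide, while the chiral-pool stereocenter (the future C7′, β to the reacting carbon) is untouched and only changes its descriptor.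

Step 3
Reactants: 6 (R)-2-methyl-7-(trimethylsilyl)hept-6-yn-1-ol
Product: 7 (R)-(7-bromo-6-methylhept-1-yn-1-yl)trimethylsilane
Conditions: CBr4, PPh3, CH2Cl2, 0 °C
Reagents that add atoms: carbon tetrabromide, BrC(Br)(Br)Br
Why: The Appel reaction converts the unhindered primary alcohol into the bromide under neutral conditions that leave the silylalkyne and the adjacent stereocenter unaffected.

Step 4
Reactants: 8 (2E,6E)-3,7,11-trimethyldodeca-2,6,10-trien-1-yl acetate ((2E,6E)-farnesyl acetate)
Product: 9 (2E,6E,10E)-12-hydroxy-3,7,11-trimethyldodeca-2,6,10-trien-1-yl acetate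
Conditions: SeO2 (cat.), t-BuOOH, salicylic acid (cat.), CH2Cl2, 0 °C → rt
Reagents that add atoms: tert-butyl hydroperoxide, CC(C)(C)OO (oxygen delivered through catalytic selenium dioxide, O=[Se]=O)
Why: Riley allylic oxidation, in which an ene reaction at the most electron-rich terminal olefin and a [2,3]-sigmatropic shift should give the (E)-allylic alcohol at the trans methyl group, the C2 olefin being deactivated by the allylic acetate.

Step 5
Reactants: 7 (R)-(7-bromo-6-methylhept-1-yn-1-yl)trimethylsilane; 9 (2E,6E,10E)-12-hydroxy-3,7,11-trimethyldodeca-2,6,10-trien-1-yl acetate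
Product: 11 (2E,6E,10E,14R)-2,6,10,14-tetramethyl-19-(trimethylsilyl)nonadeca-2,6,10-trien-18-yn-1-ol, via alkylmagnesium bromide 10 (not isolated)
Conditions: 7, Mg, I2 (cat.), THF, 45 °C; separately 9, i-PrMgCl (1.0 equiv), THF, −78 °C; then combined, Li2CuCl4 (5 mol%), THF, −78 → 0 °C; aq. NH4Cl
Reagents that add atoms: none
Why: Copper-catalysed allylic substitution of a primary allylic acetate by an alkyl Grignard reagent should occur at the α-carbon with retention of the (E)-olefin, because γ-attack would build a quaternary carbon; the pre-formed magnesium alkoxide only spectates and the (R) stereocenter of 10 is carried through unchanged.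

Step 6
Reactants: 11 (2E,6E,10E,14R)-2,6,10,14-tetramethyl-19-(trimethylsilyl)nonadeca-2,6,10-trien-18-yn-1-ol
Product: 12 [(6R,9E,13E,17E)-19-bromo-6,10,14,18-tetramethylnonadeca-9,13,17-trien-1-yn-1-yl]trimethylsilane
Conditions: PBr3, pyridine (cat.), Et2O, −10 °C
Reagents that add atoms: phosphorus tribromide, BrP(Br)Br
Why: SN2 bromination of the primary allylic alcohol through its phosphite ester at low temperature, the standard polyprenol-to-bromide conversion, should preserve the (E)-geometry.

Step 7
Reactants: 13 (2E,6E)-1-bromo-3,7,11-trimethyldodeca-2,6,10-triene ((2E,6E)-farnesyl bromide)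
Product: 14 {[(2E,6E)-3,7,11-trimethyldodeca-2,6,10-trien-1-yl]sulfonyl}benzene ((2E,6E)-farnesyl phenyl sulfone)
Conditions: PhSO2Na, DMF, rt
Reagents that add atoms: sodium benzenesulfinate, [Na+].[O-]S(=O)c1ccccc1
Why: SN2 S-alkylation of the sulfinate by the primary allylic bromide should give the allylic sulfone with unchanged (2E,6E) geometry.

Step 8
Reactants: 14 (2E,6E)-farnesyl phenyl sulfone; 12 [(6R,9E,13E,17E)-19-bromo-6,10,14,18-tetramethylnonadeca-9,13,17-trien-1-yn-1-yl]trimethylsilane
Product: 16 {[(6R,9E,13E,17E,21E,25E)-6,10,14,18,22,26,30-heptamethyl-1-(trimethylsilyl)hentriaconta-9,13,17,21,25,29-hexaen-1-yn-20-yl]sulfonyl}benzene (mixture of C20 epimers), via lithiated sulfone 15 (not isolated)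
Conditions: 14, n-BuLi, THF/DMPU, −78 °C; then 12, −78 → −20 °C
Reagents that add atoms: none
Why: Biellmann coupling, in which the sulfonyl-stabilised allylic carbanion alkylates the primary allylic bromide at its α-carbon and joins the two farnesyl-derived units head to tail without touching any olefin; the sulfonyl-bearing carbon forms as an inconsequential epimeric mixture that step 9 removes.

Step 9
Reactants: 16 C20 phenylsulfonyl hexaenyne (mixture of C20 epimers)
Product: 17 trimethyl[(6R,9E,13E,17E,21E,25E)-6,10,14,18,22,26,30-heptamethylhentriaconta-9,13,17,21,25,29-hexaen-1-yn-1-yl]silane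
Conditions: PdCl2(dppp) (5 mol%), LiEt3BH, THF, 0 °C
Reagents that add atoms: none
Why: Palladium-catalysed reductive desulfonylation (Tsuji–Trost-type ionisation of the allylic sulfone, then hydride delivery from LiEt3BH to the less substituted allyl terminus) should remove the sulfonyl group and keep the trisubstituted (E)-olefin in place, the silylalkyne being inert to the hydride.

Step 10
Reactants: 17 trimethyl[(6R,9E,13E,17E,21E,25E)-6,10,14,18,22,26,30-heptamethylhentriaconta-9,13,17,21,25,29-hexaen-1-yn-1-yl]silane
Product: 18 (6R,9E,13E,17E,21E,25E)-6,10,14,18,22,26,30-heptamethylhentriaconta-9,13,17,21,25,29-hexaen-1-yne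
Conditions: K2CO3, MeOH/THF, rt
Reagents that add atoms: none
Why: Base-mediated methanolysis of the alkynyl C–Si bond (protodesilylation) should free the terminal alkyne without affecting the olefins or the stereocenter.

Step 11
Reactants: 18 (6R,9E,13E,17E,21E,25E)-6,10,14,18,22,26,30-heptamethylhentriaconta-9,13,17,21,25,29-hexaen-1-yne; 2 2-(chloromethyl)-3-methylnaphthalene-1,4-dione
Product: 20 2-methyl-3-[(2E,7R,10E,14E,18E,22E,26E)-3,7,11,15,19,23,27,31-octamethyldotriaconta-2,10,14,18,22,26,30-heptaen-1-yl]naphthalene-1,4-dione, via alkenyldimethylalane 19 (not isolated)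
Conditions: 18, Me3Al (2 equiv), Cp2ZrCl2 (0.25 equiv), ClCH2CH2Cl, rt; volatiles removed in vacuo, THF; then 2 (1.0 equiv), NiCl2(PPh3)2 (3 mol%) pre-reduced with n-BuLi (6 mol%) to zerovalent nickel, THF, −20 °C → rt
Reagents that add atoms: trimethylaluminium, C[Al](C)C
Why: Me3Al and Cp2ZrCl2 form a polarised methylzirconocene–aluminate that adds methyl and metal syn across the terminal C≡C of 18, methyl to the internal carbon (C3′) and, after Zr-to-Al exchange, AlMe2 to C2′, giving the (E)-2-methylalk-1-enylalane 19; zerovalent nickel then inserts into the activated C–Cl bond of 2, the alkenyl group passes from aluminium to nickel, and reductive elimination forms C1′–C2′ with retention of olefin geometry. The closest known reaction type is the Negishi zirconium-catalysed carboalumination followed by nickel-catalysed alkenylalane–benzylic chloride cross-coupling, which is established for chloromethylated para-quinones. No ring is closed and no stereocenter is created, and the (R)-C7′ center, four carbons from the alkyne, is not involved. The step needs regioselective methylmetalation (secured by the unbranched 1-alkyne terminus), syn stereospecificity (inherent to the four-centre addition, hence E), chemoselectivity for the alkyne over six trisubstituted olefins (inert to carboalumination), and C–Cl coupling in preference to carbonyl addition at the quinone (secured by stripping excess Me3Al, the low nucleophilicity of alkenyl–aluminium in THF at low temperature and fast nickel turnover).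

Compound list
1 | 2-methylnaphthalene-1,4-dione (menadione) | CC1=CC(=O)c2ccccc2C1=O | starting material
2 | 2-(chloromethyl)-3-methylnaphthalene-1,4-dione | CC1=C(CCl)C(=O)c2ccccc2C1=O | intermediate
3 | (S)-3-bromo-2-methylpropan-1-ol | OC[C@H](C)CBr | starting material
4 | (4-bromobut-1-yn-1-yl)trimethylsilane | C[Si](C)(C)C#CCCBr | starting material
5 | [4-(trimethylsilyl)but-3-yn-1-yl]magnesium bromide (not isolated) | C[Si](C)(C)C#CCC[Mg]Br | intermediate
6 | (R)-2-methyl-7-(trimethylsilyl)hept-6-yn-1-ol | OC[C@H](C)CCCC#C[Si](C)(C)C | intermediate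
7 | (R)-(7-bromo-6-methylhept-1-yn-1-yl)trimethylsilane | BrC[C@H](C)CCCC#C[Si](C)(C)C | intermediate
8 | (2E,6E)-3,7,11-trimethyldodeca-2,6,10-trien-1-yl acetate ((2E,6E)-farnesyl acetate) | CC(C)=CCC/C(C)=C/CC/C(C)=C/COC(C)=O | starting material
9 | (2E,6E,10E)-12-hydroxy-3,7,11-trimethyldodeca-2,6,10-trien-1-yl acetate | OC/C(C)=C/CC/C(C)=C/CC/C(C)=C/COC(C)=O | intermediate
10 | [(R)-2-methyl-7-(trimethylsilyl)hept-6-yn-1-yl]magnesium bromide (not isolated) | Br[Mg]C[C@H](C)CCCC#C[Si](C)(C)C | intermediate
11 | (2E,6E,10E,14R)-2,6,10,14-tetramethyl-19-(trimethylsilyl)nonadeca-2,6,10-trien-18-yn-1-ol | OC/C(C)=C/CC/C(C)=C/CC/C(C)=C/CC[C@H](C)CCCC#C[Si](C)(C)C | intermediate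
12 | [(6R,9E,13E,17E)-19-bromo-6,10,14,18-tetramethylnonadeca-9,13,17-trien-1-yn-1-yl]trimethylsilane | BrC/C(C)=C/CC/C(C)=C/CC/C(C)=C/CC[C@H](C)CCCC#C[Si](C)(C)C | intermediate
13 | (2E,6E)-1-bromo-3,7,11-trimethyldodeca-2,6,10-triene ((2E,6E)-farnesyl bromide) | CC(C)=CCC/C(C)=C/CC/C(C)=C/CBr | starting material
14 | {[(2E,6E)-3,7,11-trimethyldodeca-2,6,10-trien-1-yl]sulfonyl}benzene | CC(C)=CCC/C(C)=C/CC/C(C)=C/CS(=O)(=O)c1ccccc1 | intermediate
15 | 1-lithio derivative of sulfone 14 (not isolated) | CC(C)=CCC/C(C)=C/CC/C(C)=C/C([Li])S(=O)(=O)c1ccccc1 | intermediate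
16 | {[(6R,9E,13E,17E,21E,25E)-6,10,14,18,22,26,30-heptamethyl-1-(trimethylsilyl)hentriaconta-9,13,17,21,25,29-hexaen-1-yn-20-yl]sulfonyl}benzene, mixture of C20 epimers | CC(C)=CCC/C(C)=C/CC/C(C)=C/C(S(=O)(=O)c1ccccc1)C/C(C)=C/CC/C(C)=C/CC/C(C)=C/CC[C@H](C)CCCC#C[Si](C)(C)C | intermediate
17 | trimethyl[(6R,9E,13E,17E,21E,25E)-6,10,14,18,22,26,30-heptamethylhentriaconta-9,13,17,21,25,29-hexaen-1-yn-1-yl]silane | CC(C)=CCC/C(C)=C/CC/C(C)=C/CC/C(C)=C/CC/C(C)=C/CC/C(C)=C/CC[C@H](C)CCCC#C[Si](C)(C)C | intermediate
18 | (6R,9E,13E,17E,21E,25E)-6,10,14,18,22,26,30-heptamethylhentriaconta-9,13,17,21,25,29-hexaen-1-yne | CC(C)=CCC/C(C)=C/CC/C(C)=C/CC/C(C)=C/CC/C(C)=C/CC/C(C)=C/CC[C@H](C)CCCC#C | intermediate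
19 | dimethyl[(1E,6R,9E,13E,17E,21E,25E)-2,6,10,14,18,22,26,30-octamethylhentriaconta-1,9,13,17,21,25,29-heptaen-1-yl]alumane (not isolated) | CC(C)=CCC/C(C)=C/CC/C(C)=C/CC/C(C)=C/CC/C(C)=C/CC/C(C)=C/CC[C@H](C)CCC/C(C)=C/[Al](C)C | intermediate
20 | 2-methyl-3-[(2E,7R,10E,14E,18E,22E,26E)-3,7,11,15,19,23,27,31-octamethyldotriaconta-2,10,14,18,22,26,30-heptaen-1-yl]naphthalene-1,4-dione | CC(C)=CCC/C(C)=C/CC/C(C)=C/CC/C(C)=C/CC/C(C)=C/CC/C(C)=C/CC[C@H](C)CCC/C(C)=C/CC1=C(C)C(=O)c2ccccc2C1=O | target

Total step count: 11. Longest linear sequence: 8 steps (steps 2, 3, 5, 6, 8, 9, 10, 11).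

Steps most likely to fail

Step 11. Carbonyl addition or electron transfer from the alkenylalane (or residual Me3Al) to the unprotected quinone may outrun nickel-catalysed C–Cl substitution. The fallback sets out from alkyne 18, which is methylaluminated to alane 19 as before. Alane 19 would then be coupled, under the same zerovalent nickel catalyst, with 2-(chloromethyl)-1,4-dimethoxy-3-methylnaphthalene F1, a benzylic chloride without electrophilic carbonyl groups (made from commercial 1,4-dimethoxy-2-methylnaphthalene with paraformaldehyde and HCl in AcOH). The resulting 1,4-dimethoxy-2-methyl-3-[(2E,7R,10E,14E,18E,22E,26E)-3,7,11,15,19,23,27,31-octamethyldotriaconta-2,10,14,18,22,26,30-heptaen-1-yl]naphthalene F2 would be oxidatively demethylated with (NH4)2Ce(NO3)6 in MeCN/H2O at 0 °C, which comes back to the route at 20.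

Step 5. Acetyl transfer between the magnesium alkoxide and the allylic acetate, or carbonyl attack of the Grignard reagent on the acetate, may scramble which chain end is substituted. The fallback sets out from bromide 7 (as Grignard reagent 10) and couples it (Li2CuCl4, THF, −78 → 0 °C) with (2E,6E)-farnesyl bromide 13, which carries neither hydroxyl nor ester. This should give trimethyl[(6R,9E,13E)-6,10,14,18-tetramethylnonadeca-9,13,17-trien-1-yn-1-yl]silane F3. Oxidation of F3 at the terminal trans methyl group (SeO2 cat., t-BuOOH, CH2Cl2) then comes back to the route at 11.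

Step 9. The C21=C22 olefin may migrate or lose its E geometry through the π-allylpalladium hydride intermediate, giving isomers that would be hard to separate from the C38 hydrocarbon. The fallback sets out from bromide 12 and avoids sulfone chemistry altogether, bypassing 14–16. Commercial (2E,6E)-farnesyl chloride would be converted with activated barium (from BaI2 and lithium biphenylide, THF, −78 °C) into [(2E,6E)-3,7,11-trimethyldodeca-2,6,10-trien-1-yl]barium chloride F4. Its α,α′-selective, geometry-retaining allyl–allyl coupling with 12 at −78 °C comes back to the route at 17.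

Further compounds
F1 | step 11 | 2-(chloromethyl)-1,4-dimethoxy-3-methylnaphthalene | COc1c(C)c(CCl)c(OC)c2ccccc12
F2 | step 11 | 1,4-dimethoxy-2-methyl-3-[(2E,7R,10E,14E,18E,22E,26E)-3,7,11,15,19,23,27,31-octamethyldotriaconta-2,10,14,18,22,26,30-heptaen-1-yl]naphthalene | CC(C)=CCC/C(C)=C/CC/C(C)=C/CC/C(C)=C/CC/C(C)=C/CC/C(C)=C/CC[C@H](C)CCC/C(C)=C/Cc1c(C)c(OC)c2ccccc2c1OC
F3 | step 5 | trimethyl[(6R,9E,13E)-6,10,14,18-tetramethylnonadeca-9,13,17-trien-1-yn-1-yl]silane | CC(C)=CCC/C(C)=C/CC/C(C)=C/CC[C@H](C)CCCC#C[Si](C)(C)C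
F4 | step 9 | [(2E,6E)-3,7,11-trimethyldodeca-2,6,10-trien-1-yl]barium chloride | CC(C)=CCC/C(C)=C/CC/C(C)=C/C[Ba]Cl
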